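The closed, stirred vessel holds an electrophile, a nucleophile, a free base and a protic impurity, and two earlier runs show it with less and with more nucleophile than this flask.

all flasks: electrophile 0.50 mM
- violet: nucleophile 1 equiv; free base 3 equiv; protic impurity 0.10 mM; run made earlier
- green: nucleophile 4 equiv; free base 3 equiv; protic impurity 0.10 mM; run made earlier
- flask: nucleophile 2.00 equiv; free base 3.00 equiv; protic impurity 0.100 mM; time 12 min

- violet (time / min: electrophile / %, target / %): 1.00: 70.5, 27.6; 1.50: 66.8, 28.1; 2.50: 62.9, 32.3; 4.00: 61.4, 32.1; 8.00: 59.1, 35.4; 12.0: 58.5, 37.2
- green (time / min: electrophile / %, target / %): 1.00: 17.5, 41.0; 1.50: 8.9, 32.6; 2.50: 3.2, 22.4; 4.00: 1.2, 11.2; 8.00: 0.8, 2.6; 12.0: 2.6, 0.8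

(readings scatter by 1 percentage point)

- the earlier runs do not show how much of nucleophile is bound; that part of a forecast is a guess

* part of the electrophile that has reacted at 12 min
* share of free nucleophile in free nucleophile and protonated nucleophile together, at 12 min

I keep one ledger in fractions of the electrophile charge, and I read the nucleophile as the limiting reagent. In that ledger the impurity takes one nucleophile, each reacted electrophile takes two (one to make target, one as protonated nucleophile), and each target lost onward takes one. This flask's charge gives 1.80: that is the nucleophile budget, the equivalents charged less the impurity's fraction of the charge, and I expect this flask to slow as the spending nears it.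

The violet run tests the ledger. Its budget is 0.800, and its last reading shows 41.5 % reacted and 4.30 % lost onward, a spend of 0.873. So the violet run overspends by a reading of 0.0730, which I carry over unchanged.

For this flask, the budget gives 90.0 % reacted if no target goes onward and 60.0 % if every target does. To join these ends I take the green reading at 1.00 min, where the fraction lost onward over the square of the fraction reacted reads 0.610. With that curve, budget plus overspend gives 76.0 % reacted. The free share stays a guess.

The forecast commits to 78 % reacted and 5 % free, “with the system nearly stalled by 12 min”; my figure lies slightly lower.

The flask gives 77.4 % reacted and a free share of 2.29 %.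

    nucleophile + target → over-reaction product (k = 16.7 L mol⁻¹ s⁻¹)
    acid set free + free base ⇌ salt of the base (K = 1300 L mol⁻¹, k = 828 L mol⁻¹ s⁻¹)
    nucleophile + protic impurity → quenched reagent (k = 145 L mol⁻¹ s⁻¹)
    nucleophile + acid set free ⇌ protonated nucleophile, settled at all times (K = 2.40 × 10⁶ L mol⁻¹)
    nucleophile + acid set free ⇌ idle adduct, settled at all times (K = 11000 L mol⁻¹)
    electrophile + nucleophile → acid set free + target (k = 25.1 L mol⁻¹ s⁻¹)

The link I reforge is the overspend: in this flask at 12.0 min the reacted fraction and the over-reaction product give a spend above budget of 0.0877, against my violet reading of 0.0730. The same ledger on the neighbouring flask, with 0.40 mM of protic impurity, starts from a budget of 1.20 and, with both readings unchanged, gives 54.6 % reacted. That neighbouring flask gives 58.1 %, with 41.9 % of its electrophile left.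

The runs stem from a simulated flask on assumed constants, and the scatter is random.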